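# Synthesis plan for CNP0174755.1 (3α,9β-diangeloyloxy-10βH-eremophil-11-en-8-one)

## The problem

Eremophilane numbering is used: ring A is C1–C2–C3–C4–C5–C10, ring B is C5–C6–C7–C8–C9–C10, C14 is the methyl on C5, C15 the methyl on C4, and C11–C13 the isopropenyl group on C7. The target is a cis-fused decalin (C14 and H10 both β) with six stereocentres, five of them contiguous (C3, C4, C5, C10, C9), and C5 is quaternary with a stereocentre on two sides. In the chair–chair form with C14 axial on ring A, all other substituents (3α-O, 4β-Me, 7β-isopropenyl, 9β-O) are equatorial, so C7 can follow the ring, but the two carbinols cannot simply be made from ring ketones, because the axial path of hydride is blocked by C14 at C3 and by C4 at C9. C3 can control C4 and C4 can control C5 by anti addition, whereas the cis relation C5/C10 is the weak link: on a monocyclic ring A, reagents reach C10 anti to the axial C14, and an acyl group on C10 has no useful equilibrium preference. The C8 ketone is β,γ-unsaturated and α-acyloxylated, so C7–H slips to the 7(11)-enone with acid or base, C9 can epimerise or pass on its acyl group, and the (Z)-angelates drift to tiglates; the ketone must therefore appear last, after both esters, and the isopropenyl group must be formed unconjugated. The feature that opens the problem is the fusion bond C5–C10, which carries on its α face C6, a plain CH2 on the quaternary C5, and C9, an oxygen-bearing carbon on the tertiary C10. These are exactly the CH2 and the C=O of a cyclobutanone made from a ketene and the ring-A alkene C5(Me)=C10H. Because C5 has no hydrogen, a metal placed on C6 when that ring is opened cannot β-eliminate, so the strain can be spent on the hindered C6–C7 bond.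

## Retrosynthesis

**23 ⇒ 22.** No carbon bond is cut; the C8 ketone is traced to the C8 carbinol. This makes the labile β,γ-unsaturated α-acyloxy ketone the product of one neutral oxidation. It requires that 22 carries a single free hydroxyl, at C8, with both esters already in place.

**22 ⇒ 21, cut C7–C8.** The unit C8(OH)–C7–C11(=C12) is the retron of a carbonyl-ene reaction of an aldehyde with a prenyl group. The neighbouring cuts (C5–C6, C9–C10) give an enone that needs the isopropenyl group added by enolate chemistry. The C7–C8 cut creates it unconjugated and frees only O8. Compound 21 has one ring and two stereocentres fewer. The forward reaction needs a chair transition state fixed by ring A.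

**21 ⇒ 17 + 18, cut both acyl–oxygen bonds, adjust C8.** Through 20 and 19 the aldehyde goes back to a PMB-protected primary alcohol, and both angelates go back to diol 17 and two equivalents of angelic acid 18. The two secondary alcohols are esterified in one operation while nothing base-sensitive is present.

**17 ⇒ 15, C9–H.** Through 16 the C9 carbinol is traced to ketone 15. The ketone lies between a branched ring carbon and a CH2O group, a size difference that a chiral reduction catalyst can read. Substrate bias is expected to point the other way.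

**15 ⇒ 13 + 14, cut C6–C7 and reconnect C6–C9.** C6 is neopentyl, so displacement there is hopeless, and prenylation of a C10 ketone enolate would leave C10 uncontrolled. Tying C6 to C9 in cyclobutanol 13 locks the two arms cis and stores the energy for a ring-opening coupling with bromide 14. The forward step must cleave C9–C6 rather than C9–C10.

**13 ⇒ 8 + 11, cut C8–C9.** C8 arrives with its oxygen as the organolithium 12 from stannane 11 (made from 9 and 10). The configuration created at C9 is irrelevant, since C9 becomes a ketone again.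

**8 ⇒ 6, cut C5–C6 and C9–C10 (key step).** Through 7 the cyclobutanone is the [2+2] adduct of a ketene with alkene 6. One event makes the quaternary C5 and C10, cis by geometry, and brings in two ring-B carbons with the oxygen on the correct one. Compound 6 is a monocycle with two stereocentres. The step needs attack anti to C15.

**6 ⇒ 3 ⇒ 1, cut C4–C15 and C5–C14.** Through 5 and enolate 4, alkene 6 comes from anti conjugate methylation of enone 3. Enone 3 comes through iodide 2 from the bought stereocentre of 1. C3 is thus the only stereocentre that is not made.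

## Roads not taken

Alternative 1: the obvious cut is C5–C6 and C9–C10, by Robinson annulation of a 2,3-dimethylcyclohexanone enolate with a vinyl ketone to give octalone A1.
- The forward key step is Michael addition anti to C15, then aldol condensation.
- After A1, cis hydrogenation forbids any other alkene, so the isopropenyl group must follow by aldol and dehydration at C7. That gives the conjugated 7(11)-ene and needs a strong-base deconjugation that the esters do not survive.
- C9 must be oxidised through a regiodefined enolate, and both alcohols must then be acylated beside the labile ketone or behind extra protecting groups.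
- The chosen plan makes the ketone and the isopropenyl group in the last two steps.

Alternative 2: cut C4–C5 and C1–C10. Ring B is bought as (+)-3-carene A2, whose ten carbons and configuration map onto C5–C14. It is oxidised to enone A3 and joined to diene A4 in a Diels–Alder reaction to give tricycle A5, with the cyclopropane as a masked isopropenyl group.
- cis-Fusion and C5 come in one step anti to the cyclopropane.
- The endo rule places C15 trans to C14.
- Oxygen sits on C9 as a ketone while C8 is a cyclopropane carbon, so every opening gives the 8-hydroxy-9-ketone, the wrong ketol.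
- Hydride then reaches C3 and C9 from the exposed faces and gives axial alcohols.
- The superacidic catalysts needed for a β,β-disubstituted enone endanger the cyclopropyl ketone.

Alternative 3: cut C1–C10 and C9–O. Ring B is read as a dearomatised 4-methylphenol A6, C5 being the para carbon and C8 the phenol carbon. Dienone iodide A7 would undergo radical cyclisation of C1 onto C10 with nitroxide capture at C9.
- This sets C5, C10 and C9 at once, with carbon and oxygen trans as required.
- The bond C4–C5 of A7 has no short stereocontrolled construction.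
- The choice between the two enone arms rests on chairs that differ only in an axial methyl versus an axial vinyl group.
- C7 must afterwards be alkenylated and the enone reduced, which produces the labile ketone before the esters are on.

Key step: step 5

Assumption: enantiopure (R)-4-[(tert-butyldimethylsilyl)oxy]cyclohex-2-en-1-one (1) is taken as a catalogue compound; TBS = tert-butyldimethylsilyl, PMB = 4-methoxybenzyl.

## Route

Step 1
Reactants: 1 (R)-4-[(tert-butyldimethylsilyl)oxy]cyclohex-2-en-1-one
Product: 2 (R)-4-[(tert-butyldimethylsilyl)oxy]-2-iodocyclohex-2-en-1-one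
Conditions: I2, pyridine, CH2Cl2, 0 °C to rt
Reagents that add atoms: iodine, II
Why: α-Iodination of an enone by reversible conjugate addition of pyridine, iodination of the enolate and elimination. The C3 silyl ether and its stereocentre are not involved.

Step 2
Reactants: 2 (R)-4-[(tert-butyldimethylsilyl)oxy]-2-iodocyclohex-2-en-1-one
Product: 3 (R)-4-[(tert-butyldimethylsilyl)oxy]-2-methylcyclohex-2-en-1-one
Conditions: Me2Zn, Pd(dppf)Cl2 (5 mol %), THF, 0 °C to rt
Reagents that add atoms: dimethylzinc, C[Zn]C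
Why: Negishi coupling of an α-iodoenone installs C14. The non-basic organozinc avoids elimination of the γ-silyloxy group.

Step 3
Reactants: 3 (R)-4-[(tert-butyldimethylsilyl)oxy]-2-methylcyclohex-2-en-1-one
Product: 5 (3R,4R)-4-[(tert-butyldimethylsilyl)oxy]-2,3-dimethylcyclohex-1-en-1-yl trifluoromethanesulfonate, via lithium enolate 4 (not isolated)
Conditions: Me2CuLi (MeLi, CuI), Et2O, −78 to −20 °C; then PhNTf2, THF–DMPU, −20 °C to rt
Reagents that add atoms: lithium dimethylcuprate, [Li+].C[Cu-]C; N-phenylbis(trifluoromethanesulfonimide), O=S(=O)(N(c1ccccc1)S(=O)(=O)C(F)(F)F)C(F)(F)F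
Why: Conjugate addition of a Gilman cuprate anti to the C3 silyloxy group sets C4 (C15 trans to oxygen). O-Sulfonylation of the regiodefined enolate 4 fixes the double bond between C5 and C10.

Step 4
Reactants: 5 (3R,4R)-4-[(tert-butyldimethylsilyl)oxy]-2,3-dimethylcyclohex-1-en-1-yl trifluoromethanesulfonate
Product: 6 tert-butyl{[(1R,2R)-2,3-dimethylcyclohex-3-en-1-yl]oxy}dimethylsilane
Conditions: Pd(OAc)2 (5 mol %), PPh3, HCO2H, Et3N, DMF, 60 °C
Reagents that add atoms: none
Why: Palladium-catalysed formate reduction of a vinyl triflate replaces OTf by H without moving the double bond. It gives the trisubstituted alkene C5(Me)=C10H; C3 and C4 are untouched.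

Step 5
Reactants: 6 tert-butyl{[(1R,2R)-2,3-dimethylcyclohex-3-en-1-yl]oxy}dimethylsilane
Product: 7 (1R,2R,3R,6S)-3-[(tert-butyldimethylsilyl)oxy]-8,8-dichloro-1,2-dimethylbicyclo[4.2.0]octan-7-one
Conditions: Cl3CCOCl, Zn–Cu, Et2O–DME, 25–35 °C
Reagents that add atoms: trichloroacetyl chloride, ClC(Cl)(Cl)C(Cl)=O
Why: Zinc dehalogenates the acid chloride to dichloroketene, which adds to the only alkene of 6 in a concerted but asynchronous [π2s+π2a] cycloaddition; the closest known cases are ketene cycloadditions to 1-methyl- and 1,6-dimethylcyclohexenes. The electrophilic ketene carbonyl carbon bonds ahead to the less substituted C10 while charge builds at the tertiary C5, which then takes the CCl2 carbon, so the oxygen-bearing carbon becomes C9 on C10 and the other becomes C6 on C5. The four-membered ring C5–C6–C9–C10 closes suprafacially on the alkene, so the cis relation of C6 and C9 (and of C14 and H10) is a geometric necessity and not a selectivity. The face is chosen by C4: A(1,2) strain with C14 pushes C15 pseudoaxial on the β face, so the ketene comes from the α face and C14 ends cis to C15. The quaternary C5 and C10 are thus both relayed from C4, itself relayed from C3, in one event that also brings in two ring-B carbons. Only regio- and facial selectivity are needed, since the silyl ether is inert and DME binds the zinc chloride.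

Step 6
Reactants: 7 (1R,2R,3R,6S)-3-[(tert-butyldimethylsilyl)oxy]-8,8-dichloro-1,2-dimethylbicyclo[4.2.0]octan-7-one
Product: 8 (1R,2R,3R,6S)-3-[(tert-butyldimethylsilyl)oxy]-1,2-dimethylbicyclo[4.2.0]octan-7-one
Conditions: Zn dust, AcOH, 25–40 °C
Reagents that add atoms: none
Why: Reductive dechlorination of an α,α-dichlorocyclobutanone through zinc enolates at C6. Enolisation toward the ring-fusion carbon C10 is strained, so no stereocentre is at risk.

Step 7
Reactants: 9 (tributylstannyl)methanol; 10 4-methoxybenzyl chloride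
Product: 11 tributyl{[(4-methoxybenzyl)oxy]methyl}stannane
Conditions: NaH, THF–DMF, 0 °C; then 10, Bu4NI (cat.), rt
Reagents that add atoms: none
Why: Williamson ether synthesis gives the storable precursor of the C8 nucleophile, with its oxygen already protected.

Step 8
Reactants: 11 tributyl{[(4-methoxybenzyl)oxy]methyl}stannane; 8 (1R,2R,3R,6S)-3-[(tert-butyldimethylsilyl)oxy]-1,2-dimethylbicyclo[4.2.0]octan-7-one
Product: 13 (1R,2R,3R,6S,7R)-3-[(tert-butyldimethylsilyl)oxy]-7-{[(4-methoxybenzyl)oxy]methyl}-1,2-dimethylbicyclo[4.2.0]octan-7-ol, via alkoxymethyllithium 12 (not isolated)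
Conditions: 11, n-BuLi, THF, −78 °C; then 8, −78 °C
Reagents that add atoms: none
Why: Tin–lithium exchange gives the α-alkoxy organolithium 12, which adds 1,2 to the strained and highly electrophilic cyclobutanone from its convex face. The new C9 configuration is erased in step 9.

Step 9
Reactants: 13 (1R,2R,3R,6S,7R)-3-[(tert-butyldimethylsilyl)oxy]-7-{[(4-methoxybenzyl)oxy]methyl}-1,2-dimethylbicyclo[4.2.0]octan-7-ol; 14 1-bromo-2-methylprop-1-ene
Product: 15 1-[(1S,2R,3R,4R)-4-[(tert-butyldimethylsilyl)oxy]-2,3-dimethyl-2-(3-methylbut-2-en-1-yl)cyclohexyl]-2-[(4-methoxybenzyl)oxy]ethan-1-one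
Conditions: Pd(OAc)2 (5 mol %), rac-BINAP (10 mol %), Cs2CO3, toluene, 90 °C
Reagents that add atoms: none
Why: Palladium-catalysed ring-opening cross-coupling of a tert-cyclobutanol: oxidative addition of 14, alkoxide exchange, strain-driven β-carbon elimination of the less hindered C9–C6 bond and C(sp3)–C(sp2) reductive elimination. The primary alkylpalladium on C6 has no β-hydrogen because C5 is quaternary, so coupling is its only exit. C5 and C10 are untouched and the prenyl and acyl arms stay cis.

Step 10
Reactants: 15 1-[(1S,2R,3R,4R)-4-[(tert-butyldimethylsilyl)oxy]-2,3-dimethyl-2-(3-methylbut-2-en-1-yl)cyclohexyl]-2-[(4-methoxybenzyl)oxy]ethan-1-one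
Product: 16 (1R)-1-[(1S,2R,3R,4R)-4-[(tert-butyldimethylsilyl)oxy]-2,3-dimethyl-2-(3-methylbut-2-en-1-yl)cyclohexyl]-2-[(4-methoxybenzyl)oxy]ethan-1-ol
Conditions: (R)-2-methyl-CBS-oxazaborolidine (0.5 equiv), catecholborane, toluene, −78 °C
Reagents that add atoms: none
Why: Corey–Bakshi–Shibata reduction with catecholborane, which leaves the trisubstituted alkene alone at −78 °C. The catalyst reads the branched ring carbon C10 as large and CH2OPMB as small, and the (R)-catalyst should give (9R), against the Felkin–Anh bias expected of the substrate.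

Step 11
Reactants: 16 (1R)-1-[(1S,2R,3R,4R)-4-[(tert-butyldimethylsilyl)oxy]-2,3-dimethyl-2-(3-methylbut-2-en-1-yl)cyclohexyl]-2-[(4-methoxybenzyl)oxy]ethan-1-ol
Product: 17 (1R,2R,3R,4S)-4-{(1R)-1-hydroxy-2-[(4-methoxybenzyl)oxy]ethyl}-2,3-dimethyl-3-(3-methylbut-2-en-1-yl)cyclohexan-1-ol
Conditions: TBAF, THF, 40 °C
Reagents that add atoms: none
Why: Fluoride desilylation frees O3. The PMB ether, the alkene and all stereocentres are inert.

Step 12
Reactants: 17 (1R,2R,3R,4S)-4-{(1R)-1-hydroxy-2-[(4-methoxybenzyl)oxy]ethyl}-2,3-dimethyl-3-(3-methylbut-2-en-1-yl)cyclohexan-1-ol; 18 angelic acid, (Z)-2-methylbut-2-enoic acid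
Product: 19 (1R,2R,3R,4S)-4-{(1R)-2-[(4-methoxybenzyl)oxy]-1-{[(Z)-2-methylbut-2-enoyl]oxy}ethyl}-2,3-dimethyl-3-(3-methylbut-2-en-1-yl)cyclohexyl (Z)-2-methylbut-2-enoate
Conditions: 18 (4 equiv), 2,4,6-trichlorobenzoyl chloride (4 equiv), Et3N, toluene, rt; then 17, 80 °C
Reagents that add atoms: angelic acid (second equivalent of 18), C/C=C(/C)C(=O)O
Why: Yamaguchi-type mixed-anhydride esterification run without a nucleophilic catalyst, the conditions under which angelates keep their Z geometry. The diol takes up two equivalents of 18, one on O3 and one on O9, so the mixed anhydride is made in excess before 17 is added. Both secondary alcohols are acylated in one operation while the molecule holds no base-sensitive group.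

Step 13
Reactants: 19 (1R,2R,3R,4S)-4-{(1R)-2-[(4-methoxybenzyl)oxy]-1-{[(Z)-2-methylbut-2-enoyl]oxy}ethyl}-2,3-dimethyl-3-(3-methylbut-2-en-1-yl)cyclohexyl (Z)-2-methylbut-2-enoate
Product: 20 (1R,2R,3R,4S)-4-{(1R)-2-hydroxy-1-{[(Z)-2-methylbut-2-enoyl]oxy}ethyl}-2,3-dimethyl-3-(3-methylbut-2-en-1-yl)cyclohexyl (Z)-2-methylbut-2-enoate
Conditions: DDQ, CH2Cl2–pH 7 buffer, 0 °C
Reagents that add atoms: none
Why: Oxidative cleavage of a PMB ether at neutral pH spares the esters and alkenes and gives little chance of acyl migration from O9 to O8.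

Step 14
Reactants: 20 (1R,2R,3R,4S)-4-{(1R)-2-hydroxy-1-{[(Z)-2-methylbut-2-enoyl]oxy}ethyl}-2,3-dimethyl-3-(3-methylbut-2-en-1-yl)cyclohexyl (Z)-2-methylbut-2-enoate
Product: 21 (1R,2R,3R,4S)-2,3-dimethyl-3-(3-methylbut-2-en-1-yl)-4-{(1R)-1-{[(Z)-2-methylbut-2-enoyl]oxy}-2-oxoethyl}cyclohexyl (Z)-2-methylbut-2-enoate
Conditions: Dess–Martin periodinane, NaHCO3, CH2Cl2, 0 °C
Reagents that add atoms: none
Why: Buffered Dess–Martin oxidation gives the α-acyloxy aldehyde without base, so C9 should hold. The aldehyde is used at once.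

Step 15
Reactants: 21 (1R,2R,3R,4S)-2,3-dimethyl-3-(3-methylbut-2-en-1-yl)-4-{(1R)-1-{[(Z)-2-methylbut-2-enoyl]oxy}-2-oxoethyl}cyclohexyl (Z)-2-methylbut-2-enoate
Product: 22 (3R,4R,5R,7R,8R,9R,10S)-8-hydroxyeremophil-11-ene-3,9-diyl bis[(Z)-2-methylbut-2-enoate]
Conditions: Me2AlCl (2.5 equiv), CH2Cl2, −78 °C
Reagents that add atoms: none
Why: Type I intramolecular carbonyl-ene reaction, the closure known from citronellal to isopulegol, here helped by the quaternary C5 and the activated aldehyde. Ring B forms through the chair that keeps 3-O and 4-Me equatorial on ring A and 9-O equatorial on ring B, which places the isopropenyl group equatorial (7β) and O8 equatorial (8α) on the cis-decalin. The alkene is formed unconjugated, and O8 is the only free hydroxyl.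

Step 16
Reactants: 22 (3R,4R,5R,7R,8R,9R,10S)-8-hydroxyeremophil-11-ene-3,9-diyl bis[(Z)-2-methylbut-2-enoate]
Product: 23 (3R,4R,5R,7R,9R,10S)-8-oxoeremophil-11-ene-3,9-diyl bis[(Z)-2-methylbut-2-enoate] (CNP0174755.1)
Conditions: Dess–Martin periodinane, NaHCO3, CH2Cl2, 0 °C to rt
Reagents that add atoms: none
Why: Buffered Dess–Martin oxidation of a homoallylic alcohol, as in isopulegol to isopulegone, forms the ketone under neutral conditions. C7 and C9 already hold their equatorial, more stable configurations.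

## Compound list

1 | (R)-4-[(tert-butyldimethylsilyl)oxy]cyclohex-2-en-1-one | O=C1C=C[C@H](O[Si](C)(C)C(C)(C)C)CC1 | starting material
2 | (R)-4-[(tert-butyldimethylsilyl)oxy]-2-iodocyclohex-2-en-1-one | O=C1C(I)=C[C@H](O[Si](C)(C)C(C)(C)C)CC1 | intermediate
3 | (R)-4-[(tert-butyldimethylsilyl)oxy]-2-methylcyclohex-2-en-1-one | O=C1C(C)=C[C@H](O[Si](C)(C)C(C)(C)C)CC1 | intermediate
4 | lithium (3R,4R)-4-[(tert-butyldimethylsilyl)oxy]-2,3-dimethylcyclohex-1-en-1-olate | CC1=C(O[Li])CC[C@@H](O[Si](C)(C)C(C)(C)C)[C@@H]1C | intermediate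
5 | (3R,4R)-4-[(tert-butyldimethylsilyl)oxy]-2,3-dimethylcyclohex-1-en-1-yl trifluoromethanesulfonate | CC1=C(OS(=O)(=O)C(F)(F)F)CC[C@@H](O[Si](C)(C)C(C)(C)C)[C@@H]1C | intermediate
6 | tert-butyl{[(1R,2R)-2,3-dimethylcyclohex-3-en-1-yl]oxy}dimethylsilane | CC1=CCC[C@@H](O[Si](C)(C)C(C)(C)C)[C@@H]1C | intermediate
7 | (1R,2R,3R,6S)-3-[(tert-butyldimethylsilyl)oxy]-8,8-dichloro-1,2-dimethylbicyclo[4.2.0]octan-7-one | C[C@H]1[C@H](O[Si](C)(C)C(C)(C)C)CC[C@@H]2C(=O)C(Cl)(Cl)[C@]12C | intermediate
8 | (1R,2R,3R,6S)-3-[(tert-butyldimethylsilyl)oxy]-1,2-dimethylbicyclo[4.2.0]octan-7-one | C[C@H]1[C@H](O[Si](C)(C)C(C)(C)C)CC[C@@H]2C(=O)C[C@]12C | intermediate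
9 | (tributylstannyl)methanol | CCCC[Sn](CCCC)(CCCC)CO | starting material
10 | 4-methoxybenzyl chloride | COc1ccc(CCl)cc1 | starting material
11 | tributyl{[(4-methoxybenzyl)oxy]methyl}stannane | CCCC[Sn](CCCC)(CCCC)COCc1ccc(OC)cc1 | intermediate
12 | {[(4-methoxybenzyl)oxy]methyl}lithium | [Li]COCc1ccc(OC)cc1 | intermediate
13 | (1R,2R,3R,6S,7R)-3-[(tert-butyldimethylsilyl)oxy]-7-{[(4-methoxybenzyl)oxy]methyl}-1,2-dimethylbicyclo[4.2.0]octan-7-ol | C[C@H]1[C@H](O[Si](C)(C)C(C)(C)C)CC[C@@H]2[C@@](O)(COCc3ccc(OC)cc3)C[C@]12C | intermediate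
14 | 1-bromo-2-methylprop-1-ene | CC(C)=CBr | starting material
15 | 1-[(1S,2R,3R,4R)-4-[(tert-butyldimethylsilyl)oxy]-2,3-dimethyl-2-(3-methylbut-2-en-1-yl)cyclohexyl]-2-[(4-methoxybenzyl)oxy]ethan-1-one | C[C@H]1[C@H](O[Si](C)(C)C(C)(C)C)CC[C@H](C(=O)COCc2ccc(OC)cc2)[C@]1(C)CC=C(C)C | intermediate
16 | (1R)-1-[(1S,2R,3R,4R)-4-[(tert-butyldimethylsilyl)oxy]-2,3-dimethyl-2-(3-methylbut-2-en-1-yl)cyclohexyl]-2-[(4-methoxybenzyl)oxy]ethan-1-ol | C[C@H]1[C@H](O[Si](C)(C)C(C)(C)C)CC[C@H]([C@@H](O)COCc2ccc(OC)cc2)[C@]1(C)CC=C(C)C | intermediate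
17 | (1R,2R,3R,4S)-4-{(1R)-1-hydroxy-2-[(4-methoxybenzyl)oxy]ethyl}-2,3-dimethyl-3-(3-methylbut-2-en-1-yl)cyclohexan-1-ol | C[C@H]1[C@H](O)CC[C@H]([C@@H](O)COCc2ccc(OC)cc2)[C@]1(C)CC=C(C)C | intermediate
18 | angelic acid, (Z)-2-methylbut-2-enoic acid | C/C=C(/C)C(=O)O | starting material
19 | (1R,2R,3R,4S)-4-{(1R)-2-[(4-methoxybenzyl)oxy]-1-{[(Z)-2-methylbut-2-enoyl]oxy}ethyl}-2,3-dimethyl-3-(3-methylbut-2-en-1-yl)cyclohexyl (Z)-2-methylbut-2-enoate | C[C@H]1[C@H](OC(=O)/C(C)=C\C)CC[C@H]([C@@H](OC(=O)/C(C)=C\C)COCc2ccc(OC)cc2)[C@]1(C)CC=C(C)C | intermediate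
20 | (1R,2R,3R,4S)-4-{(1R)-2-hydroxy-1-{[(Z)-2-methylbut-2-enoyl]oxy}ethyl}-2,3-dimethyl-3-(3-methylbut-2-en-1-yl)cyclohexyl (Z)-2-methylbut-2-enoate | C[C@H]1[C@H](OC(=O)/C(C)=C\C)CC[C@H]([C@@H](OC(=O)/C(C)=C\C)CO)[C@]1(C)CC=C(C)C | intermediate
21 | (1R,2R,3R,4S)-2,3-dimethyl-3-(3-methylbut-2-en-1-yl)-4-{(1R)-1-{[(Z)-2-methylbut-2-enoyl]oxy}-2-oxoethyl}cyclohexyl (Z)-2-methylbut-2-enoate | C[C@H]1[C@H](OC(=O)/C(C)=C\C)CC[C@H]([C@@H](OC(=O)/C(C)=C\C)C=O)[C@]1(C)CC=C(C)C | intermediate
22 | (3R,4R,5R,7R,8R,9R,10S)-8-hydroxyeremophil-11-ene-3,9-diyl bis[(Z)-2-methylbut-2-enoate] | C=C(C)[C@H]1C[C@@]2(C)[C@H](CC[C@@H](OC(=O)/C(C)=C\C)[C@@H]2C)[C@@H](OC(=O)/C(C)=C\C)[C@@H]1O | intermediate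
23 | (3R,4R,5R,7R,9R,10S)-8-oxoeremophil-11-ene-3,9-diyl bis[(Z)-2-methylbut-2-enoate] (CNP0174755.1) | C=C(C)[C@H]1C[C@@]2(C)[C@H](CC[C@@H](OC(=O)/C(C)=C\C)[C@@H]2C)[C@@H](OC(=O)/C(C)=C\C)C1=O | target

## Step count and least certain steps

Total step count: 16. Longest linear sequence: 15 (steps 1–6 and 8–16); step 7 is a side branch.

**Step 5 (key step).**
- Risk: facial selectivity may be eroded. In the half-chair that holds C15 pseudoaxial, the C3 silyloxy group is axial on the face that must be attacked. Zinc chloride may also strip the silyl ether.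
- Fallback: it gives up the four-membered tie, sets out from 3 and returns at 16.
  - Conjugate methylation of 3 and trapping of the enolate with prenyl bromide gives the 2-methyl-2-prenyl ketone F1.
  - Wittig reaction with (methoxymethylene)triphenylphosphorane gives the enol ether F2.
  - Mild acid hydrolysis gives both C10 epimers of the aldehyde.
  - The cis aldehyde F3 is separated, and the other epimer is re-equilibrated with an amine base and recycled.
  - Addition of 12 to F3, for which the Felkin–Anh model predicts (9R), gives 16.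

**Step 9.**
- Risk: β-carbon elimination may take the C9–C10 bond, followed by β-hydride elimination. The product may also epimerise at C10 under carbonate at 90 °C, where no useful equilibrium preference for the cis arms exists.
- Fallback: it sets out from 8 and returns at 15 by ring expansion and cleavage.
  - Trimethylsilyldiazomethane with BF3·OEt2 inserts CH2 next to the less substituted carbon to give the cis-hydrindan-1-one F4, in which cis fusion is also the stable one.
  - LDA and Me3SiCl give the kinetic silyl enol ether F5.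
  - Ozonolysis gives the aldehyde acid F6.
  - Excess isopropylidenetriphenylphosphorane gives the prenyl acid F7.
  - Two equivalents of 12 convert the acid into 15.

**Step 10.**
- Risk: catalyst and substrate preferences are opposed, so diastereoselection may be low. Slow reduction of the hindered ketone would leave room for hydroboration of the prenyl group.
- Fallback: it uses the substrate bias and an inversion, sets out from 15 and returns at 19.
  - L-Selectride should give the (9S) alcohol F8.
  - A Mitsunobu reaction with 18 inverts C9 and gives the C9 angelate F9.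
  - HF·pyridine gives the C3 alcohol F10.
  - The conditions of step 12, now with one hydroxyl to acylate, complete 19.

**Step 12.**
- Risk: acylation of the hindered C9 carbinol may be slow, so the reaction may stall at the C3 monoester, and long heating may isomerise Z to E.
- Fallback: it builds the double bonds on the ester, sets out from 17 and returns at 19.
  - Carbodiimide coupling with two equivalents of 2-[bis(2,2,2-trifluoroethoxy)phosphoryl]propanoic acid gives the bis(phosphonopropionate) F11.
  - Still–Gennari olefination with acetaldehyde (KHMDS, 18-crown-6, −78 °C) gives both Z-alkenes.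

**Step 15.**
- Risk: several processes could lower the return. These are capture of the tertiary cation by chloride, methyl transfer to the aldehyde, epimerisation of the α-acyloxy aldehyde on the Lewis acid, and acyl shift from O9 to the new O8 alkoxide.
- Fallback: it replaces the ene reaction by an allylmetal addition, sets out from 20 and returns at 22.
  - Ene-type chlorination of the electron-rich prenyl group (NCS, cat. PhSeCl) gives the allylic chloride F12.
  - Dess–Martin oxidation gives the chloro aldehyde F13.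
  - CrCl2 in THF (Nozaki–Hiyama allylation) closes C7–C8 through the γ-carbon of the allylchromium and regenerates the isopropenyl group.

## Further compounds

F1 | step 5 | (2R,3R,4R)-4-[(tert-butyldimethylsilyl)oxy]-2,3-dimethyl-2-(3-methylbut-2-en-1-yl)cyclohexan-1-one | C[C@H]1[C@H](O[Si](C)(C)C(C)(C)C)CCC(=O)[C@]1(C)CC=C(C)C
F2 | step 5 | tert-butyl{[(1R,2R,3R)-4-(methoxymethylidene)-2,3-dimethyl-3-(3-methylbut-2-en-1-yl)cyclohexyl]oxy}dimethylsilane (E/Z) | COC=C1CC[C@@H](O[Si](C)(C)C(C)(C)C)[C@H](C)[C@@]1(C)CC=C(C)C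
F3 | step 5 | (1S,2R,3R,4R)-4-[(tert-butyldimethylsilyl)oxy]-2,3-dimethyl-2-(3-methylbut-2-en-1-yl)cyclohexane-1-carbaldehyde | O=C[C@H]1CC[C@@H](O[Si](C)(C)C(C)(C)C)[C@H](C)[C@@]1(C)CC=C(C)C
F4 | step 9 | (3aR,4R,5R,7aS)-5-[(tert-butyldimethylsilyl)oxy]-3a,4-dimethyloctahydro-1H-inden-1-one | C[C@H]1[C@H](O[Si](C)(C)C(C)(C)C)CC[C@@H]2C(=O)CC[C@]12C
F5 | step 9 | tert-butyl{[(3aR,4R,5R,7aS)-3a,4-dimethyl-1-[(trimethylsilyl)oxy]-3a,4,5,6,7,7a-hexahydro-3H-inden-5-yl]oxy}dimethylsilane | C[C@H]1[C@H](O[Si](C)(C)C(C)(C)C)CC[C@@H]2C(O[Si](C)(C)C)=CC[C@]12C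
F6 | step 9 | (1S,2R,3R,4R)-4-[(tert-butyldimethylsilyl)oxy]-2,3-dimethyl-2-(2-oxoethyl)cyclohexane-1-carboxylic acid | C[C@H]1[C@H](O[Si](C)(C)C(C)(C)C)CC[C@H](C(=O)O)[C@]1(C)CC=O
F7 | step 9 | (1S,2R,3R,4R)-4-[(tert-butyldimethylsilyl)oxy]-2,3-dimethyl-2-(3-methylbut-2-en-1-yl)cyclohexane-1-carboxylic acid | C[C@H]1[C@H](O[Si](C)(C)C(C)(C)C)CC[C@H](C(=O)O)[C@]1(C)CC=C(C)C
F8 | step 10 | (1S)-1-[(1S,2R,3R,4R)-4-[(tert-butyldimethylsilyl)oxy]-2,3-dimethyl-2-(3-methylbut-2-en-1-yl)cyclohexyl]-2-[(4-methoxybenzyl)oxy]ethan-1-ol | C[C@H]1[C@H](O[Si](C)(C)C(C)(C)C)CC[C@H]([C@H](O)COCc2ccc(OC)cc2)[C@]1(C)CC=C(C)C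
F9 | step 10 | (1R)-1-[(1S,2R,3R,4R)-4-[(tert-butyldimethylsilyl)oxy]-2,3-dimethyl-2-(3-methylbut-2-en-1-yl)cyclohexyl]-2-[(4-methoxybenzyl)oxy]ethyl (Z)-2-methylbut-2-enoate | C[C@H]1[C@H](O[Si](C)(C)C(C)(C)C)CC[C@H]([C@@H](OC(=O)/C(C)=C\C)COCc2ccc(OC)cc2)[C@]1(C)CC=C(C)C
F10 | step 10 | (1R)-1-[(1S,2R,3R,4R)-4-hydroxy-2,3-dimethyl-2-(3-methylbut-2-en-1-yl)cyclohexyl]-2-[(4-methoxybenzyl)oxy]ethyl (Z)-2-methylbut-2-enoate | C[C@H]1[C@H](O)CC[C@H]([C@@H](OC(=O)/C(C)=C\C)COCc2ccc(OC)cc2)[C@]1(C)CC=C(C)C
F11 | step 12 | bis{2-[bis(2,2,2-trifluoroethoxy)phosphoryl]propanoate} of diol 17 | C[C@H]1[C@H](OC(=O)C(C)P(=O)(OCC(F)(F)F)OCC(F)(F)F)CC[C@H]([C@@H](OC(=O)C(C)P(=O)(OCC(F)(F)F)OCC(F)(F)F)COCc2ccc(OC)cc2)[C@]1(C)CC=C(C)C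
F12 | step 15 | (1R,2R,3R,4S)-3-(2-chloro-3-methylbut-3-en-1-yl)-4-{(1R)-2-hydroxy-1-{[(Z)-2-methylbut-2-enoyl]oxy}ethyl}-2,3-dimethylcyclohexyl (Z)-2-methylbut-2-enoate (epimers at CHCl) | C[C@H]1[C@H](OC(=O)/C(C)=C\C)CC[C@H]([C@@H](OC(=O)/C(C)=C\C)CO)[C@]1(C)CC(Cl)C(C)=C
F13 | step 15 | (1R,2R,3R,4S)-3-(2-chloro-3-methylbut-3-en-1-yl)-2,3-dimethyl-4-{(1R)-1-{[(Z)-2-methylbut-2-enoyl]oxy}-2-oxoethyl}cyclohexyl (Z)-2-methylbut-2-enoate (epimers at CHCl) | C[C@H]1[C@H](OC(=O)/C(C)=C\C)CC[C@H]([C@@H](OC(=O)/C(C)=C\C)C=O)[C@]1(C)CC(Cl)C(C)=C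
A1 | alternative 1 | (4aR,5R,6R)-6-[(tert-butyldimethylsilyl)oxy]-4a,5-dimethyl-4,4a,5,6,7,8-hexahydronaphthalen-2(3H)-one | C[C@H]1[C@H](O[Si](C)(C)C(C)(C)C)CCC2=CC(=O)CC[C@]12C
A2 | alternative 2 | (+)-3-carene, (1S,6R)-3,7,7-trimethylbicyclo[4.1.0]hept-3-ene | CC1=CC[C@@H]2[C@H](C1)C2(C)C
A3 | alternative 2 | car-3-en-5-one from (+)-3-carene | CC1=CC(=O)[C@@H]2[C@H](C1)C2(C)C
A4 | alternative 2 | (Z)-tert-butyldimethyl(penta-1,3-dien-3-yloxy)silane | C/C=C(\O[Si](C)(C)C(C)(C)C)C=C
A5 | alternative 2 | endo Diels–Alder adduct of A3 and A4 (cis-fused, C15 trans to C14, cyclopropane on C7/C8, C9 ketone) | C[C@@H]1C(O[Si](C)(C)C(C)(C)C)=CC[C@@H]2C(=O)[C@@H]3[C@H](C[C@]12C)C3(C)C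
A6 | alternative 3 | 4-methylphenol | Cc1ccc(O)cc1
A7 | alternative 3 | 4-{(2R,3R)-3-[(tert-butyldimethylsilyl)oxy]-5-iodopentan-2-yl}-4-methylcyclohexa-2,5-dien-1-one | C[C@@H]([C@@H](CCI)O[Si](C)(C)C(C)(C)C)C1(C)C=CC(=O)C=C1
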